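The depside ester linking the central oxygen of ring A to the C1' carboxyl of ring B is formed late. The plan rests on assembling ring B from open-chain pieces. In a single photochemical and thermal operation an unsaturated diazo ketone and tert-butoxyethyne merge into the fully substituted benzoate, closing ring B with propyl at C2'. The step exploits the meta-related oxygens at C4' and C6' of ring B: O–C6' emerges as a free phenol beside the C1' ester, O–C4' arrives as a tert-butyl ether, so only C6' can be methylated. The precursor is a fumarate-like benzyl 4-oxo-enoate, propyl-branched at the carbon next to the ketone and ending in a diazomethyl group.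

Key step: step 7

Remark on the chemistry: ring B locants are C1' (carboxyl), C2' (propyl), C4' (OH) and C6' (OMe); ring A, numbered as the phenyl ester, has C1 (O-acyl), C2 and C6 (OH), C3 (acetyl) and C4 (pentyl); the target has no stereocentre, and the alkene geometries of the early intermediates disappear in the arene.

Step 1
Reactants: 1 butyltriphenylphosphonium bromide
Product: 3 3-(triphenylphosphoranylidene)hexan-2-one, via butylidenetriphenylphosphorane 2 (not isolated)
Conditions: n-BuLi (1.0 equiv per 1), THF, 0 °C; AcCl (0.5 equiv), −78 °C → rt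
Reagents that add atoms: acetyl chloride, CC(=O)Cl
Why: C-acylation of a non-stabilised phosphorus ylide by an acid chloride should work because the second equivalent of 2 deprotonates the acylphosphonium salt (transylidation) and leaves a keto-stabilised ylide that survives aqueous work-up.

Step 2
Reactants: 4 dibenzyl (2R,3R)-tartrate
Product: 5 benzyl glyoxylate
Conditions: H5IO6, Et2O, rt; used fresh
Reagents that add atoms: none
Why: Malaprade-type cleavage of the vicinal diol should give two molecules of aldehyde per tartrate in a non-aqueous medium that limits hydrate formation, and both stereocentres of 4 are consumed.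

Step 3
Reactants: 3 3-(triphenylphosphoranylidene)hexan-2-one; 5 benzyl glyoxylate
Product: 6 benzyl (E)-4-oxo-3-propylpent-2-enoate
Conditions: CH2Cl2, 0 °C → rt
Reagents that add atoms: none
Why: Wittig olefination of a very electrophilic aldehyde with an alpha-branched keto-stabilised ylide follows the usual preference of stabilised ylides and should place the ester trans to the acetyl group (E), any Z isomer being removed by chromatography.

Step 4
Reactants: 6 benzyl (E)-4-oxo-3-propylpent-2-enoate
Product: 8 benzyl (E)-5-diazo-4-oxo-3-propylpent-2-enoate, via trifluoroacetyl diketone 7 (not isolated)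
Conditions: LiN(SiMe3)2, THF, −78 °C; CF3CO2CH2CF3, −78 °C; 5% HCl work-up; MsN3, Et3N, H2O (1 equiv), MeCN, rt
Reagents that add atoms: 2,2,2-trifluoroethyl trifluoroacetate, O=C(OCC(F)(F)F)C(F)(F)F (atoms kept only in 7); methanesulfonyl azide, CS(=O)(=O)N=[N+]=[N-]
Why: Detrifluoroacetylative diazo transfer (kinetic alpha'-enolate, Claisen-type trifluoroacetylation, Regitz-type transfer with loss of the trifluoroacetyl group) is the established entry to alpha'-diazo enones, and it keeps the doubly activated C=C away from diazomethane, which would add to it as a 1,3-dipole to give pyrazolines.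

Step 5
Reactants: 9 tert-butyl vinyl ether
Product: 11 (Z)-1-bromo-2-(tert-butoxy)ethene, via dibromo ether 10 (not isolated)
Conditions: Br2, CH2Cl2, −78 °C; Et3N, −78 °C → rt
Reagents that add atoms: bromine, BrBr
Why: Electrophilic bromination of the enol ether followed by base-induced loss of the oxygen-activated alpha-bromide (dehydrobromination) should favour the cis bromovinyl ether, the isomer set up for anti elimination in the next step.

Step 6
Reactants: 11 (Z)-1-bromo-2-(tert-butoxy)ethene
Product: 13 tert-butoxyethyne, via sodium acetylide 12 (not isolated)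
Conditions: NaNH2 (2.5 equiv), NH3(l), −33 °C; cold H2O, pentane; concentrated and distilled under reduced pressure below rt
Reagents that add atoms: NaNH2, [Na+].[NH2-] (sodium kept only in 12)
Why: Anti E2 dehydrobromination of a 2-halovinyl ether is the classical ynol ether synthesis, and the product stays protected as its acetylide until the cold quench.

Step 7
Reactants: 8 benzyl (E)-5-diazo-4-oxo-3-propylpent-2-enoate; 13 tert-butoxyethyne
Product: 18 benzyl 4-(tert-butoxy)-2-hydroxy-6-propylbenzoate, via vinylketene 14 (not isolated), via cyclobutenone 15 (not isolated), via dienylketene 16 (not isolated), via cyclohexadienone 17 (not isolated)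
Conditions: 13 (2.5 equiv), degassed CH2Cl2, hν (300 nm), 15–20 °C; volatiles removed cold; toluene, 80 °C
Reagents that add atoms: none
Why: Light expels N2 from 8 and the alkenyl group shifts from the carbonyl carbon to the former diazo carbon (Wolff rearrangement, which itself makes C2'–C3'), and the ketene carbon of the resulting vinylketene 14 is attacked by the unsubstituted carbon of 13 in a (2+2) cycloaddition that sets C5'–C6' and C3'–C4' in cyclobutenone 15. On warming, 15 opens by reversible conrotatory 4π cleavage of its C3'–C6' bond to dienylketene 16, and ring B is closed by thermal disrotatory 6π electrocyclisation of the ketene carbon onto the ester-bearing alkene terminus (C1'–C6'), after which beta-keto ester 17 enolises to the chelated phenol 18. The closest known reaction type is the Danheiser benzannulation in its diazo ketone form, established for unsaturated diazo ketones with alkoxy- and siloxyalkynes. The sp3 centres of 15 and 17 are transient and vanish on aromatisation, so no stereocentre has to be controlled. The step needs regioselective ketene–alkyne union, secured by the oxygen-polarised triple bond of 13 (nucleophilic CH terminus, hence O–C4' meta to O–C6'), and carbon rather than ester-oxygen attack in the closure, secured by the E alkene of 8, which turns H and not the ester toward the ketene. Since 13 sheds isobutene on gentle warming, the photolysis is run cool and the excess alkyne is evaporated cold before the thermal stage.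

Step 8
Reactants: 18 benzyl 4-(tert-butoxy)-2-hydroxy-6-propylbenzoate
Product: 19 benzyl 4-(tert-butoxy)-2-methoxy-6-propylbenzoate
Conditions: MeI, K2CO3, DMF, rt → 40 °C
Reagents that add atoms: iodomethane, CI
Why: Williamson methylation can only strike the single free hydroxyl at C6', and the polar solvent overcomes its chelation to the ester while the tert-butyl ether and the benzyl ester stay inert.

Step 9
Reactants: 19 benzyl 4-(tert-butoxy)-2-methoxy-6-propylbenzoate
Product: 20 4-(tert-butoxy)-2-methoxy-6-propylbenzoic acid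
Conditions: H2 (1 atm), 10% Pd/C, EtOAc, rt
Reagents that add atoms: none
Why: Hydrogenolysis frees the acid without the forcing hydroxide that a 2,6-disubstituted benzoate would need, and the aryl tert-butyl and methyl ethers are untouched.

Step 10
Reactants: 21 olivetol (5-pentylbenzene-1,3-diol)
Product: 22 2-iodo-5-pentylbenzene-1,3-diol
Conditions: I2, NaHCO3, THF–H2O, 0 °C
Reagents that add atoms: iodine, II
Why: Electrophilic iodination of a resorcinol under hydrogencarbonate buffering is kinetically directed to the carbon between the two oxygens, and the pentyl group further shields the other two positions.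

Step 11
Reactants: 22 2-iodo-5-pentylbenzene-1,3-diol
Product: 23 1,3-bis(benzyloxy)-2-iodo-5-pentylbenzene
Conditions: BnBr (2.3 equiv), K2CO3, DMF, rt
Reagents that add atoms: benzyl bromide, BrCc1ccccc1
Why: Double Williamson benzylation of two equivalent phenols is routine, and the aryl iodide is inert to carbonate.

Step 12
Reactants: 23 1,3-bis(benzyloxy)-2-iodo-5-pentylbenzene
Product: 26 2,6-bis(benzyloxy)-4-pentylphenol, via arylmagnesium chloride 24 (not isolated), via dimethyl boronate 25 (not isolated)
Conditions: iPrMgCl·LiCl, THF, 0 °C → rt; B(OMe)3, −20 °C → rt; AcOH, 30% H2O2, 0 °C → rt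
Reagents that add atoms: isopropylmagnesium chloride, CC(C)[Mg]Cl (Mg and Cl kept only in 24); trimethyl borate, COB(OC)OC (atoms kept only in 25); hydrogen peroxide, OO (the phenol oxygen)
Why: Iodine–magnesium exchange assisted by the two flanking ether oxygens avoids the benzylic deprotonation that threatens direct lithiation of a dibenzyl ether, and borylation followed by oxidative 1,2-aryl shift under acidic peroxide (which limits protodeboronation) delivers the central phenol.

Step 13
Reactants: 26 2,6-bis(benzyloxy)-4-pentylphenol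
Product: 29 1-[2,4-bis(benzyloxy)-3-hydroxy-6-pentylphenyl]ethan-1-one, via aryl acetate 27 (not isolated), via keto acetate 28 (not isolated)
Conditions: AcOH, (CF3CO)2O, H3PO4 (cat.), CH2Cl2, 0 °C → rt; aq. NaHCO3 wash; K2CO3 (cat.), MeOH, rt
Reagents that add atoms: acetic acid, CC(=O)O
Why: Friedel–Crafts acylation by acetyl trifluoroacetate first caps the phenol as its acetate and then acylates one of the two symmetry-equivalent ring positions (ortho and para to benzyloxy groups) without a metal Lewis acid that would strip benzyl ethers, the first acetyl group stops further acylation, and mild methanolysis removes only the aryl acetate.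

Step 14
Reactants: 20 4-(tert-butoxy)-2-methoxy-6-propylbenzoic acid; 29 1-[2,4-bis(benzyloxy)-3-hydroxy-6-pentylphenyl]ethan-1-one
Product: 31 3-acetyl-2,6-bis(benzyloxy)-4-pentylphenyl 4-(tert-butoxy)-2-methoxy-6-propylbenzoate, via acid chloride 30 (not isolated)
Conditions: 20, Me2C=C(Cl)NMe2, CH2Cl2, 0 °C → rt; then 29, Et3N, DMAP (cat.), CH2Cl2, rt
Reagents that add atoms: 1-chloro-N,N,2-trimethylprop-1-en-1-amine, CC(C)=C(Cl)N(C)C (chlorine kept only in 30)
Why: The chloroenamine makes the hindered acid chloride under neutral conditions that spare the tert-butyl ether, and DMAP-catalysed acylation (nucleophilic catalysis) can only reach the one free hydroxyl of 29.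

Step 15
Reactants: 31 3-acetyl-2,6-bis(benzyloxy)-4-pentylphenyl 4-(tert-butoxy)-2-methoxy-6-propylbenzoate
Product: 32 3-acetyl-2,6-bis(benzyloxy)-4-pentylphenyl 4-hydroxy-2-methoxy-6-propylbenzoate
Conditions: TFA–CH2Cl2 (1:4), 0 °C
Reagents that add atoms: none
Why: E1-type acidolysis of the aryl tert-butyl ether is run while ring A is still benzylated and therefore a poor trap for the tert-butyl cation, the aryl benzoate is stable to cold acid, and any early loss of a benzyl group would only anticipate step 16.

Step 16
Reactants: 32 3-acetyl-2,6-bis(benzyloxy)-4-pentylphenyl 4-hydroxy-2-methoxy-6-propylbenzoate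
Product: 33 3-acetyl-2,6-dihydroxy-4-pentylphenyl 4-hydroxy-2-methoxy-6-propylbenzoate (target)
Conditions: H2 (1 atm), 10% Pd/C, EtOAc, rt, stopped at the calculated uptake
Reagents that add atoms: none
Why: Neutral hydrogenolysis of the two aryl benzyl ethers exposes the flanking hydroxyls without acid or base, so the hindered benzoate should not migrate, and the crowded, chelated aryl ketone should resist reduction at this pressure.

Compound list
1 | butyltriphenylphosphonium bromide | CCCC[P+](c1ccccc1)(c1ccccc1)c1ccccc1.[Br-] | starting material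
2 | butylidenetriphenylphosphorane | CCCC=P(c1ccccc1)(c1ccccc1)c1ccccc1 | intermediate
3 | 3-(triphenylphosphoranylidene)hexan-2-one | CCCC(C(C)=O)=P(c1ccccc1)(c1ccccc1)c1ccccc1 | intermediate
4 | dibenzyl (2R,3R)-tartrate | O[C@@H](C(=O)OCc1ccccc1)[C@@H](O)C(=O)OCc1ccccc1 | starting material
5 | benzyl glyoxylate (benzyl 2-oxoacetate) | O=CC(=O)OCc1ccccc1 | intermediate
6 | benzyl (E)-4-oxo-3-propylpent-2-enoate | CCC/C(C(C)=O)=C\C(=O)OCc1ccccc1 | intermediate
7 | benzyl (E)-7,7,7-trifluoro-4,6-dioxo-3-propylhept-2-enoate | CCC/C(C(=O)CC(=O)C(F)(F)F)=C\C(=O)OCc1ccccc1 | intermediate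
8 | benzyl (E)-5-diazo-4-oxo-3-propylpent-2-enoate | CCC/C(C(=O)C=[N+]=[N-])=C\C(=O)OCc1ccccc1 | intermediate
9 | tert-butyl vinyl ether | C=COC(C)(C)C | starting material
10 | 1,2-dibromo-1-(tert-butoxy)ethane (racemic) | BrCC(Br)OC(C)(C)C | intermediate
11 | (Z)-1-bromo-2-(tert-butoxy)ethene | Br/C=C\OC(C)(C)C | intermediate
12 | sodium 2-(tert-butoxy)ethynide | [Na+].[C-]#COC(C)(C)C | intermediate
13 | tert-butoxyethyne | C#COC(C)(C)C | intermediate
14 | benzyl (E)-5-oxo-3-propylpenta-2,4-dienoate (vinylketene) | CCC/C(C=C=O)=C\C(=O)OCc1ccccc1 | intermediate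
15 | benzyl (E)-3-[2-(tert-butoxy)-4-oxocyclobut-2-en-1-yl]hex-2-enoate (racemic) | CCC/C(=C\C(=O)OCc1ccccc1)C1C(=O)C=C1OC(C)(C)C | intermediate
16 | benzyl (2E,4E)-5-(tert-butoxy)-7-oxo-3-propylhepta-2,4,6-trienoate (dienylketene) | O=C=C/C(OC(C)(C)C)=C\C(CCC)=C\C(=O)OCc1ccccc1 | intermediate
17 | benzyl 4-(tert-butoxy)-2-oxo-6-propylcyclohexa-3,5-diene-1-carboxylate (racemic) | CCCC1=CC(OC(C)(C)C)=CC(=O)C1C(=O)OCc1ccccc1 | intermediate
18 | benzyl 4-(tert-butoxy)-2-hydroxy-6-propylbenzoate | CCCc1cc(OC(C)(C)C)cc(O)c1C(=O)OCc1ccccc1 | intermediate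
19 | benzyl 4-(tert-butoxy)-2-methoxy-6-propylbenzoate | CCCc1cc(OC(C)(C)C)cc(OC)c1C(=O)OCc1ccccc1 | intermediate
20 | 4-(tert-butoxy)-2-methoxy-6-propylbenzoic acid | CCCc1cc(OC(C)(C)C)cc(OC)c1C(=O)O | intermediate
21 | olivetol (5-pentylbenzene-1,3-diol) | CCCCCc1cc(O)cc(O)c1 | starting material
22 | 2-iodo-5-pentylbenzene-1,3-diol | CCCCCc1cc(O)c(I)c(O)c1 | intermediate
23 | 1,3-bis(benzyloxy)-2-iodo-5-pentylbenzene | CCCCCc1cc(OCc2ccccc2)c(I)c(OCc2ccccc2)c1 | intermediate
24 | [2,6-bis(benzyloxy)-4-pentylphenyl]magnesium chloride | CCCCCc1cc(OCc2ccccc2)c([Mg]Cl)c(OCc2ccccc2)c1 | intermediate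
25 | dimethyl [2,6-bis(benzyloxy)-4-pentylphenyl]boronate | CCCCCc1cc(OCc2ccccc2)c(B(OC)OC)c(OCc2ccccc2)c1 | intermediate
26 | 2,6-bis(benzyloxy)-4-pentylphenol | CCCCCc1cc(OCc2ccccc2)c(O)c(OCc2ccccc2)c1 | intermediate
27 | 2,6-bis(benzyloxy)-4-pentylphenyl acetate | CCCCCc1cc(OCc2ccccc2)c(OC(C)=O)c(OCc2ccccc2)c1 | intermediate
28 | 3-acetyl-2,6-bis(benzyloxy)-4-pentylphenyl acetate | CCCCCc1cc(OCc2ccccc2)c(OC(C)=O)c(OCc2ccccc2)c1C(C)=O | intermediate
29 | 1-[2,4-bis(benzyloxy)-3-hydroxy-6-pentylphenyl]ethan-1-one | CCCCCc1cc(OCc2ccccc2)c(O)c(OCc2ccccc2)c1C(C)=O | intermediate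
30 | 4-(tert-butoxy)-2-methoxy-6-propylbenzoyl chloride | CCCc1cc(OC(C)(C)C)cc(OC)c1C(=O)Cl | intermediate
31 | 3-acetyl-2,6-bis(benzyloxy)-4-pentylphenyl 4-(tert-butoxy)-2-methoxy-6-propylbenzoate | CCCCCc1cc(OCc2ccccc2)c(OC(=O)c2c(CCC)cc(OC(C)(C)C)cc2OC)c(OCc2ccccc2)c1C(C)=O | intermediate
32 | 3-acetyl-2,6-bis(benzyloxy)-4-pentylphenyl 4-hydroxy-2-methoxy-6-propylbenzoate | CCCCCc1cc(OCc2ccccc2)c(OC(=O)c2c(CCC)cc(O)cc2OC)c(OCc2ccccc2)c1C(C)=O | intermediate
33 | 3-acetyl-2,6-dihydroxy-4-pentylphenyl 4-hydroxy-2-methoxy-6-propylbenzoate | CCCCCc1cc(O)c(OC(=O)c2c(CCC)cc(O)cc2OC)c(O)c1C(C)=O | target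

Total step count: 16. Longest linear sequence: 9 steps (1, 3, 4, 7, 8, 9, 14, 15, 16).

Steps most likely to fail

Step 7. Capture of the short-lived vinylketene by the ynol ether may lose out to three processes:
- ketene dimerisation;
- dipolar addition of the diazo group to the activated alkene of a second molecule;
- thermal fragmentation of the ynol ether.

The fallback takes ring B from the aromatic pool instead of annulating it. It sets out from 29 and comes back at 33. Commercial 5-propylbenzene-1,3-diol F1 would be formylated (POCl3, DMF, Vilsmeier–Haack) to 2,4-dihydroxy-6-propylbenzaldehyde F2. Benzylation at the non-chelated para hydroxyl (BnBr, one equivalent, K2CO3, acetone) would give 4-(benzyloxy)-2-hydroxy-6-propylbenzaldehyde F3. Methylation (MeI, K2CO3, DMF) would give 4-(benzyloxy)-2-methoxy-6-propylbenzaldehyde F4, and Pinnick oxidation (NaClO2, NaH2PO4, 2-methylbut-2-ene) would give 4-(benzyloxy)-2-methoxy-6-propylbenzoic acid F5. Condensation of this acid with 29 by (CF3CO)2O in toluene, the classical depside coupling now free of acid-labile groups, would give 3-acetyl-2,6-bis(benzyloxy)-4-pentylphenyl 4-(benzyloxy)-2-methoxy-6-propylbenzoate F6. One hydrogenolysis (H2, 10% Pd/C, EtOAc) of that compound gives 33.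

Step 4. Deprotonation at the acetyl methyl may be overtaken by conjugate self-addition of the enolate to the strongly electrophilic enoate, or by removal of a gamma proton from the propyl branch. The fallback avoids any lithium enolate. It sets out from 6 and comes back at 8. Soft enolisation (TBSOTf, Et3N, CH2Cl2, 0 °C) would give benzyl (E)-4-[(tert-butyldimethylsilyl)oxy]-3-propylpenta-2,4-dienoate F7. Bromination of this silyl dienol ether (NBS, THF, −78 °C → 0 °C) would give benzyl (E)-5-bromo-4-oxo-3-propylpent-2-enoate F8. Alkylation of N,N'-ditosylhydrazine with this bromo ketone, followed by double sulfinate elimination (DBU, THF, 0 °C), would give 8.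

Step 13. Acid-promoted loss or migration of benzyl groups, above all of the ether that ends up ortho to the new ketone, may outrun C-acylation of the hindered position. The fallback replaces electrophilic acylation by cross-coupling. It sets out from 26 and comes back at 28, which is then methanolysed to 29 as in the route. Acetylation (Ac2O, pyridine) would give 27, this time isolated. Ionic bromination (NBS, MeCN, 0 °C) would give 2,6-bis(benzyloxy)-3-bromo-4-pentylphenyl acetate F9. Stille coupling with tributyl(1-ethoxyvinyl)stannane (Pd(PPh3)4, toluene, 100 °C) would give 2,6-bis(benzyloxy)-3-(1-ethoxyvinyl)-4-pentylphenyl acetate F10. Brief hydrolysis of the enol ether (1 M HCl, THF, rt) would give 28.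

Further compounds
F1 | step 7 | 5-propylbenzene-1,3-diol | CCCc1cc(O)cc(O)c1
F2 | step 7 | 2,4-dihydroxy-6-propylbenzaldehyde | CCCc1cc(O)cc(O)c1C=O
F3 | step 7 | 4-(benzyloxy)-2-hydroxy-6-propylbenzaldehyde | CCCc1cc(OCc2ccccc2)cc(O)c1C=O
F4 | step 7 | 4-(benzyloxy)-2-methoxy-6-propylbenzaldehyde | CCCc1cc(OCc2ccccc2)cc(OC)c1C=O
F5 | step 7 | 4-(benzyloxy)-2-methoxy-6-propylbenzoic acid | CCCc1cc(OCc2ccccc2)cc(OC)c1C(=O)O
F6 | step 7 | 3-acetyl-2,6-bis(benzyloxy)-4-pentylphenyl 4-(benzyloxy)-2-methoxy-6-propylbenzoate | CCCCCc1cc(OCc2ccccc2)c(OC(=O)c2c(CCC)cc(OCc3ccccc3)cc2OC)c(OCc2ccccc2)c1C(C)=O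
F7 | step 4 | benzyl (E)-4-[(tert-butyldimethylsilyl)oxy]-3-propylpenta-2,4-dienoate | CCC/C(C(=C)O[Si](C)(C)C(C)(C)C)=C\C(=O)OCc1ccccc1
F8 | step 4 | benzyl (E)-5-bromo-4-oxo-3-propylpent-2-enoate | CCC/C(C(=O)CBr)=C\C(=O)OCc1ccccc1
F9 | step 13 | 2,6-bis(benzyloxy)-3-bromo-4-pentylphenyl acetate | CCCCCc1cc(OCc2ccccc2)c(OC(C)=O)c(OCc2ccccc2)c1Br
F10 | step 13 | 2,6-bis(benzyloxy)-3-(1-ethoxyvinyl)-4-pentylphenyl acetate | CCCCCc1cc(OCc2ccccc2)c(OC(C)=O)c(OCc2ccccc2)c1C(=C)OCC
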